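Early in the alpha run, 3.00 h in, E stood at 13.8% of the X charged and L at 1.9%. By 15.0 h they read 2.3% and 4.7%. I had to decide which flask to charge next, so I needed to know what E costs per hour in L.

| flask | X | Z | Q | J | remark | time |
|---|---|---|---|---|---|---|
| alpha | 14 mM | 0.90 equiv | 1 equiv | 0.70 mM | run made earlier |  |
| eta | 14 mM | 0.90 equiv | 2 equiv | 0.70 mM | run made earlier |  |
| red | 14 mM | 0.900 equiv | 1.00 equiv (fed, over 15 h) | 0.700 mM | all else is in the flask from the start; the feed brings no volume worth counting | 40 h |
| teal | 14 mM (fed, over 15 h) | 0.900 equiv | 1.00 equiv | 0.700 mM | all else is in the flask from the start; the feed brings no volume worth counting | 40 h |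
| amber | 14 mM | 0.900 equiv | 1.00 equiv | 0.700 mM | everything together at the start | 40 h |

| run | time / h | E / % | L / % | X / % |
|---|---|---|---|---|
| alpha | 3.00 | 13.8 | 1.9 | 84.1 |
| alpha | 8.00 | 4.7 | 4.0 | 90.0 |
| alpha | 15.0 | 2.3 | 4.7 | 92.5 |
| alpha | 40.0 | 0.8 | 6.5 | 93.9 |
| eta | 1.00 | 14.5 | 1.2 | 83.9 |
| eta | 2.00 | 9.0 | 1.4 | 89.2 |
| eta | 3.00 | 5.1 | 1.2 | 92.9 |
| eta | 4.00 | 4.1 | 1.2 | 94.4 |

(standard deviation of a reading: 0.5 percentage points)

- the flask that comes out highest in share of E in E plus L, or "all alike" when all lie within 1.5 percentage points (red / teal / amber / all alike)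
- share of E in E plus L at the end, red
- share of E in E plus L at the end, teal
- share of E in E plus L at the end, amber



Over those hours 1/E rose nearly in a straight line, with slope b, and that lets the rate of L be integrated in closed form. I took dL/dt = kL·E, where kL, a first-order rate constant, is the fraction of E turning to L per hour.

b = (1/E late − 1/E early) / Δt = 3.02 h⁻¹

A = ∫E dt = ln(E early / E late) / b = 0.593 h

kL = ΔL / A = 0.0472 h⁻¹

The line gave 4.47% at 8.00 h, against a reading of 4.7%. A is the exposure: the whole charge sitting as E for that long.

Early E halved in about 2.40 h, while the path to L has a half-life of 14.7 h, so the fall outran the leak. The feed takes 15 h, longer than that fall. In teal, then, I expected Q to meet Z before much X had come. In red, E held near its early reading through the feed would make 9.77% of L, more than alpha's 6.5%. Alpha's last E read 0.8% with a scatter of 0.5 percentage points, so my own reckoning committed to an order of L, teal lowest and red highest, and gave no shares. I chose teal.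

The forecast differed from my reckoning in giving shares: it named teal as highest, with 7% for red, 17% for teal and 11% for amber, on the ground “Q consumes Z before X arrives”.

The flasks gave shares of 1.19% for red, 11.8% for teal and 3.67% for amber, with teal highest. L ended at 14.3%, 2.40% and 6.19% in the same flask order.

    X + Z ⇌ E (K = 65.0 M⁻¹, k = 65.0 M⁻¹ h⁻¹)
    Z + Q → D (k = 74.0 M⁻¹ h⁻¹)
    Q + J → G (k = 29.0 M⁻¹ h⁻¹)
    E → L (k = 0.0430 h⁻¹)

In teal, E fell from 1.95% at 15.0 h to 0.319% at 40.0 h. Taken as exponential, that is an exposure of 0.226 h, and kL turns it into 1.07% of L, where teal gained 0.95 points. The neighbour, red with 3.60 equiv of Z, ended with Q at 0%, X at 13.1% and E at 20.4%. Taking φ = E/(X+E) at its end value, 0.609, X+E falls as exp(−kL·φ·t), which gives L = 68.3%. That neighbour held 66.5% of L, and its share was 23.5%.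

(The earlier runs and the new flask come from a simulation on assumed constants; noise was put on by code.)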